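**Retrosynthetic overview**

1. Target 17 ⇒ diol lactone 15 + ethyl (S)-3-hydroxybutanoate 16, joined last by lipase acylation of the primary allylic OH only.
2. Lactone ring (second ring formed) ⇒ epoxy acid 14: the O1–C5 bond is made by 5-endo opening of a trans-(S,S) vinyl epoxide by the carboxyl group, with inversion at C5, as in the presumed biogenesis.
3. Oxirane (first ring formed) ⇒ allylic bromide 9 + prenal 11: chiral-sulfide ylide epoxidation makes the C4–C5 bond and sets both stereocentres.
4. Bromide 9 ⇒ aldehyde 6 + methyl acrylate 7 by Morita–Baylis–Hillman reaction, then SN2′ bromination, which fixes the alkylidene geometry.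
5. Aldehyde 6 ⇒ neryl acetate 1 by Schenck ene reaction, then Claisen rearrangement (2Z from nerol, 6E from the chair transition state).

Lactone locants used below: O1, C2 (C=O), C3 (alkylidene carbon), C4 (CHOH), C5 (CH–O). In the target C4 is S, C5 is R, the ring substituents are trans, and the exocyclic olefin is E.

Assumption: sulfide 10 is taken as purchasable (otherwise two steps from (2S,5S)-hexane-2,5-diol), and its sense of induction with allylic ylides is taken, from memory of its benzylic ylides and a steric model, to make the ylide carbon S in a trans epoxide; if the sense proved opposite, the (2S,5S) sulfide would be used with no other change.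

**Route**

Step 1
Reactants: 1 neryl acetate [(2Z)-3,7-dimethylocta-2,6-dien-1-yl acetate]
Product: 3 (2Z)-6-hydroxy-3,7-dimethylocta-2,7-dien-1-yl acetate (racemic), via secondary allylic hydroperoxide 2 (not isolated)
Conditions: O2, hν (white LED), tetraphenylporphyrin (0.5 mol %), CH2Cl2, 0 °C; then PPh3 (1.1 equiv), 0 °C → rt; chromatography
Reagents that add atoms: oxygen (as singlet oxygen), O=O
Why: Schenck ene reaction: singlet oxygen attacks only the electron-rich 6,7-olefin (the 2,3-olefin is deactivated by the allylic acetoxy group) and abstraction from the (Z)-methyl gives the secondary hydroperoxide (about 1:1 with the separable tertiary regioisomer), which PPh3 reduces; the new carbinol centre is racemic and is erased in step 2.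

Step 2
Reactants: 3 (2Z)-6-hydroxy-3,7-dimethylocta-2,7-dien-1-yl acetate; 4 ethyl vinyl ether
Product: 6 (2Z,6E)-3,7-dimethyl-10-oxodeca-2,6-dien-1-yl acetate, via allyl vinyl ether 5 (not isolated)
Conditions: Hg(OAc)2 (0.2 equiv), 4 as solvent, reflux, 24 h; K2CO3, concentrate; PhMe, 120 °C (sealed), 4 h
Reagents that add atoms: none
Why: Hg(OAc)2-catalysed transvinylation followed by Claisen rearrangement through a chair transition state with the side chain equatorial gives the γ,δ-unsaturated aldehyde with the (6E) trisubstituted olefin (expected about 9:1 or better, minor isomer removed on AgNO3-impregnated silica), leaving the acetate and the (2Z) olefin untouched.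

Step 3
Reactants: 6 (2Z,6E)-3,7-dimethyl-10-oxodeca-2,6-dien-1-yl acetate; 7 methyl acrylate
Product: 8 methyl (6E,10Z)-12-acetoxy-3-hydroxy-6,10-dimethyl-2-methylidenedodeca-6,10-dienoate (racemic)
Conditions: 3-hydroxyquinuclidine (0.3 equiv), 7 (3 equiv), neat, rt, 3–5 d
Reagents that add atoms: none
Why: Morita–Baylis–Hillman reaction (amine adds to the acrylate, the enolate adds to the aldehyde, the amine is eliminated) is an addition without by-product, and its racemic carbinol centre disappears in step 4.

Step 4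
Reactants: 8 methyl (6E,10Z)-12-acetoxy-3-hydroxy-6,10-dimethyl-2-methylidenedodeca-6,10-dienoate
Product: 9 methyl (2Z,6E,10Z)-12-acetoxy-2-(bromomethyl)-6,10-dimethyldodeca-2,6,10-trienoate
Conditions: NBS (1.3 equiv) and Me2S (1.5 equiv) premixed, CH2Cl2, 0 °C → rt
Reagents that add atoms: N-bromosuccinimide, O=C1CCC(=O)N1Br
Why: Corey–Kim-type activation of the allylic alcohol as an alkoxysulfonium salt and SN2′ attack of bromide give the thermodynamically preferred (2Z)-2-(bromomethyl)enoate (chain anti to the ester), which is the geometry of the future exocyclic olefin.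

Step 5
Reactants: 9 methyl (2Z,6E,10Z)-12-acetoxy-2-(bromomethyl)-6,10-dimethyldodeca-2,6,10-trienoate; 10 (2R,5R)-2,5-dimethylthiolane; 11 prenal (3-methylbut-2-enal)
Product: 13 methyl (2E,6E,10Z)-12-acetoxy-6,10-dimethyl-2-[(2S,3S)-3-(2-methylprop-1-en-1-yl)oxiran-2-yl]dodeca-2,6,10-trienoate, via allylic sulfonium bromide 12 (not isolated)
Conditions: 10 (1.5 equiv), MeCN, rt, 4 h; then 11 (2 equiv), Cs2CO3 (1.5 equiv), −20 → 0 °C
Reagents that add atoms: none
Why: Proposed new method: S-alkylation of the C2-symmetric sulfide by the activated allylic bromide gives 12, Cs2CO3 forms the semistabilised allylic ylide, which adds through its α-carbon to the carbonyl of 11 on the face not shielded by the neighbouring ring methyl group, and the anti-betaine closes to the trans-(2S,3S) vinyl epoxide with release of 10 and retention of the enoate geometry; the closest known reaction type is the chiral-sulfide-mediated Corey–Chaykovsky epoxidation of aldehydes with allyl halides (enantioselectivities there are typically 80–90 % ee), extended here to an ester-bearing allylic bromide.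

Step 6
Reactants: 13 methyl (2E,6E,10Z)-12-acetoxy-6,10-dimethyl-2-[(2S,3S)-3-(2-methylprop-1-en-1-yl)oxiran-2-yl]dodeca-2,6,10-trienoate
Product: 15 (3E,4S,5R)-4-hydroxy-3-[(4E,8Z)-10-hydroxy-4,8-dimethyldeca-4,8-dien-1-ylidene]-5-(2-methylprop-1-en-1-yl)oxolan-2-one, via epoxy acid 14 (not isolated)
Conditions: LiOH·H2O (3 equiv), THF/H2O 3:1, 0 °C → rt; then 1 M HCl to pH 3, 0 °C → rt
Reagents that add atoms: lithium hydroxide, [Li+].[OH-]
Why: Saponification frees the carboxyl group (and the C1 alcohol), and on acidification the acid opens the vinyl epoxide at its allylic carbon in an anti, SN2-like 5-endo epoxide-opening lactonization that mirrors the presumed biogenesis, so C5 is set by inversion (S in the epoxide, R in the lactone), C4 keeps its S configuration with the epoxide oxygen as its hydroxyl, and the trans lactone with the (E)-alkylidene of 13 results; the 4-exo alternative (β-lactone) is strained and attack at the non-allylic carbon is electronically disfavoured.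

Step 7
Reactants: 15 (3E,4S,5R)-4-hydroxy-3-[(4E,8Z)-10-hydroxy-4,8-dimethyldeca-4,8-dien-1-ylidene]-5-(2-methylprop-1-en-1-yl)oxolan-2-one; 16 ethyl (3S)-3-hydroxybutanoate
Product: 17 (2Z,6E,10E)-10-[(4S,5R)-4-hydroxy-5-(2-methylprop-1-en-1-yl)-2-oxooxolan-3-ylidene]-3,7-dimethyldeca-2,6-dien-1-yl (3S)-3-hydroxybutanoate (CNP0214472.1)
Conditions: Novozym 435 (immobilised Candida antarctica lipase B), 16 (5 equiv), PhMe, 45 °C, 200 mbar (EtOH removal)
Reagents that add atoms: none
Why: Lipase-catalysed transesterification acylates only the unhindered primary allylic alcohol, leaves the hindered ring carbinol and the (S)-configured secondary hydroxyl of the acyl donor (the slow-reacting enantiomer for this lipase) free, and carries the stereocentre of 16 over unchanged.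

**Compound list**

1 | neryl acetate, (2Z)-3,7-dimethylocta-2,6-dien-1-yl acetate | CC(C)=CCC/C(C)=C\COC(C)=O | starting material
2 | (2Z)-6-hydroperoxy-3,7-dimethylocta-2,7-dien-1-yl acetate (racemic, not isolated) | CC(=C)C(OO)CC/C(C)=C\COC(C)=O | intermediate
3 | (2Z)-6-hydroxy-3,7-dimethylocta-2,7-dien-1-yl acetate (racemic) | CC(=C)C(O)CC/C(C)=C\COC(C)=O | intermediate
4 | ethyl vinyl ether | C=COCC | starting material
5 | (2Z)-6-(ethenyloxy)-3,7-dimethylocta-2,7-dien-1-yl acetate (racemic, not isolated) | CC(=C)C(OC=C)CC/C(C)=C\COC(C)=O | intermediate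
6 | (2Z,6E)-3,7-dimethyl-10-oxodeca-2,6-dien-1-yl acetate | O=CCC/C(C)=C/CC/C(C)=C\COC(C)=O | intermediate
7 | methyl acrylate | C=CC(=O)OC | starting material
8 | methyl (6E,10Z)-12-acetoxy-3-hydroxy-6,10-dimethyl-2-methylidenedodeca-6,10-dienoate (racemic) | C=C(C(=O)OC)C(O)CC/C(C)=C/CC/C(C)=C\COC(C)=O | intermediate
9 | methyl (2Z,6E,10Z)-12-acetoxy-2-(bromomethyl)-6,10-dimethyldodeca-2,6,10-trienoate | COC(=O)/C(CBr)=C/CC/C(C)=C/CC/C(C)=C\COC(C)=O | intermediate
10 | (2R,5R)-2,5-dimethylthiolane (chiral mediator, recovered) | C[C@@H]1CC[C@@H](C)S1 | starting material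
11 | prenal, 3-methylbut-2-enal | CC(C)=CC=O | starting material
12 | (2R,5R)-1-[(2Z,6E,10Z)-12-acetoxy-2-(methoxycarbonyl)-6,10-dimethyldodeca-2,6,10-trien-1-yl]-2,5-dimethylthiolan-1-ium bromide (not isolated) | C[C@@H]1CC[C@@H](C)[S+]1C/C(=C\CC/C(C)=C/CC/C(C)=C\COC(C)=O)C(=O)OC.[Br-] | intermediate
13 | methyl (2E,6E,10Z)-12-acetoxy-6,10-dimethyl-2-[(2S,3S)-3-(2-methylprop-1-en-1-yl)oxiran-2-yl]dodeca-2,6,10-trienoate | COC(=O)/C(=C/CC/C(C)=C/CC/C(C)=C\COC(C)=O)[C@@H]1O[C@H]1C=C(C)C | intermediate
14 | (2E,6E,10Z)-12-hydroxy-6,10-dimethyl-2-[(2S,3S)-3-(2-methylprop-1-en-1-yl)oxiran-2-yl]dodeca-2,6,10-trienoic acid (not isolated) | OC(=O)/C(=C/CC/C(C)=C/CC/C(C)=C\CO)[C@@H]1O[C@H]1C=C(C)C | intermediate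
15 | (3E,4S,5R)-4-hydroxy-3-[(4E,8Z)-10-hydroxy-4,8-dimethyldeca-4,8-dien-1-ylidene]-5-(2-methylprop-1-en-1-yl)oxolan-2-one | CC(C)=C[C@H]1OC(=O)/C(=C/CC/C(C)=C/CC/C(C)=C\CO)[C@@H]1O | intermediate
16 | ethyl (3S)-3-hydroxybutanoate | CCOC(=O)C[C@H](C)O | starting material
17 | (2Z,6E,10E)-10-[(4S,5R)-4-hydroxy-5-(2-methylprop-1-en-1-yl)-2-oxooxolan-3-ylidene]-3,7-dimethyldeca-2,6-dien-1-yl (3S)-3-hydroxybutanoate | CC(C)=C[C@H]1OC(=O)/C(=C/CC/C(C)=C/CC/C(C)=C\COC(=O)C[C@H](C)O)[C@@H]1O | target

**Step count and risks**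

Total steps: 7. Longest linear sequence: 7 steps (1 → 17).

The three steps most likely to fail:

Step 5 is the least secure, because an ester-bearing allylic ylide may give low enantioselectivity, cis/trans mixtures or attack through its γ-carbon. The fallback sets out from 9 and comes back at 13, replacing reagent control at sulfur by iminium catalysis. Oxidation of the bromide with N-methylmorpholine N-oxide (MeCN, rt) gives methyl (2E,6E,10Z)-12-acetoxy-2-formyl-6,10-dimethyldodeca-2,6,10-trienoate F2. Wittig reaction with (triphenylphosphoranylidene)acetaldehyde (1 equiv, CH2Cl2, rt) gives methyl (2E,6E,10Z)-12-acetoxy-6,10-dimethyl-2-[(1E)-3-oxoprop-1-en-1-yl]dodeca-2,6,10-trienoate F3. Epoxidation with aqueous H2O2 and (R)-2-{bis[3,5-bis(trifluoromethyl)phenyl](trimethylsilyloxy)methyl}pyrrolidine (10 mol %, CH2Cl2, rt) gives methyl (2E,6E,10Z)-12-acetoxy-2-[(2S,3R)-3-formyloxiran-2-yl]-6,10-dimethyldodeca-2,6,10-trienoate F4. The sense is assigned by analogy with cinnamaldehyde. Isopropylidenetriphenylphosphorane (from isopropyltriphenylphosphonium iodide and KHMDS, THF, −78 °C) then turns the formyl group into the 2-methylprop-1-enyl group, which is 13.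

Step 6 may suffer from slow hydrolysis of the hindered enoate, hydroxide addition to the epoxy-enoate, or solvolysis of the vinyl epoxide. The fallback sets out from 13 and comes back at 15, avoiding base and using the ester carbonyl as the nucleophile. BF3·OEt2 (CH2Cl2, −78 °C) makes the methyl ester oxygen open the epoxide at the allylic carbon with inversion, and aqueous work-up of the lactonium ion releases methanol to give (2Z,6E,10E)-10-[(4S,5R)-4-hydroxy-5-(2-methylprop-1-en-1-yl)-2-oxooxolan-3-ylidene]-3,7-dimethyldeca-2,6-dien-1-yl acetate F5. Novozym 435 with n-butanol (tert-butyl methyl ether, 40 °C) then removes the primary acetate to give 15.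

Step 1 gives at best about half of the material as the wanted regioisomer. The fallback sets out from 1 and comes back at 3, at the cost of one extra step. Ozonolysis restricted to the electron-rich 6,7-olefin (O3, CH2Cl2/pyridine, −78 °C, then Me2S) gives (2Z)-3-methyl-6-oxohex-2-en-1-yl acetate F1. Isopropenylmagnesium bromide (1.0 equiv, THF, −78 °C) then adds to the aldehyde faster than to the acetate and gives 3.

**Further compounds**

F1 | step 1 | (2Z)-3-methyl-6-oxohex-2-en-1-yl acetate | O=CCC/C(C)=C\COC(C)=O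
F2 | step 5 | methyl (2E,6E,10Z)-12-acetoxy-2-formyl-6,10-dimethyldodeca-2,6,10-trienoate | COC(=O)/C(C=O)=C/CC/C(C)=C/CC/C(C)=C\COC(C)=O
F3 | step 5 | methyl (2E,6E,10Z)-12-acetoxy-6,10-dimethyl-2-[(1E)-3-oxoprop-1-en-1-yl]dodeca-2,6,10-trienoate | COC(=O)/C(=C/CC/C(C)=C/CC/C(C)=C\COC(C)=O)/C=C/C=O
F4 | step 5 | methyl (2E,6E,10Z)-12-acetoxy-2-[(2S,3R)-3-formyloxiran-2-yl]-6,10-dimethyldodeca-2,6,10-trienoate | COC(=O)/C(=C/CC/C(C)=C/CC/C(C)=C\COC(C)=O)[C@@H]1O[C@H]1C=O
F5 | step 6 | (2Z,6E,10E)-10-[(4S,5R)-4-hydroxy-5-(2-methylprop-1-en-1-yl)-2-oxooxolan-3-ylidene]-3,7-dimethyldeca-2,6-dien-1-yl acetate | CC(C)=C[C@H]1OC(=O)/C(=C/CC/C(C)=C/CC/C(C)=C\COC(C)=O)[C@@H]1O
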